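The ten-membered carbocycle is traced back to a carvone-derived cyclohexane (C1, C6–C10) by cutting C3–C4 and rejoining C1–C6. The feature exploited is the C1 ketone flanked by C2=C3 (the furanone double bond) and by the C5/C6 diol, read as a former E-alkene: a cyclodeca-2,5-dienone, the retron of an alkynyl anionic oxy-Cope shift. In one operation this step expands the six-membered ring by four atoms, forms C3–C4 and sets C4. Its precursor is a 1-ethynyl-2-(E)-propenylcyclohexanol with the ethynyl and propenyl groups trans-diequatorial, silyl ethers on O8 and O10 and a silyloxymethylvinyl group on C7.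

Key step: step 12

Remark: germacrane locants are used for every intermediate (C1 = carvone carbonyl carbon, C10 = its methyl-bearing carbon, C12 = oxygen-bearing carbon of the former isopropenyl group and later lactone carbonyl, C13 = exocyclic methylene); the allene axis of 20 and the transient centres of 26, F3 and F4 are left undefined because they are erased in the same or the next operation.

Step 1
Reactants: 1 (R)-carvone
Product: 2 (R)-5-(3-chloroprop-1-en-2-yl)-2-methylcyclohex-2-en-1-one
Conditions: Ca(OCl)2, CO2 (dry ice), CH2Cl2/H2O, 0 °C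
Reagents that add atoms: calcium hypochlorite, [Ca+2].[O-]Cl.[O-]Cl
Why: Hypochlorous acid released in situ chlorinates the electron-rich isopropenyl group in an ene-type allylic chlorination (chlorine on C12, the 1,1-disubstituted C11=C13 alkene is kept), while the electron-poor enone and the C7 stereocentre are not touched.

Step 2
Reactants: 2 (R)-5-(3-chloroprop-1-en-2-yl)-2-methylcyclohex-2-en-1-one
Product: 4 (R)-5-(3-hydroxyprop-1-en-2-yl)-2-methylcyclohex-2-en-1-one, via allylic acetate 3 (not isolated)
Conditions: KOAc, Bu4NI (cat.), DMF, 60 °C; then K2CO3 (cat.), MeOH, 0 °C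
Reagents that add atoms: potassium acetate, CC(=O)[O-].[K+]
Why: SN2 displacement of the primary allylic chloride by acetate followed by mild transesterification gives the allylic alcohol without exposing the enone to a strong base.

Step 3
Reactants: 4 (R)-5-(3-hydroxyprop-1-en-2-yl)-2-methylcyclohex-2-en-1-one
Product: 5 12-O-TBDPS enone
Conditions: TBDPSCl, imidazole, DMF, 0 °C → rt
Reagents that add atoms: tert-butyl(chloro)diphenylsilane, CC(C)(C)[Si](Cl)(c1ccccc1)c1ccccc1
Why: Imidazole-promoted silylation of the primary alcohol installs an ether that should survive the enolate, peroxide, hydride and mild fluoride steps and is removed only in step 15.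

Step 4
Reactants: 5 12-O-TBDPS enone; 6 allyl bromide
Product: 8 6-allyl enone (6,7-trans), via lithium dienolate 7 (not isolated)
Conditions: LiN(iPr)2, THF, −78 °C; then allyl bromide, −78 → −30 °C
Reagents that add atoms: none
Why: Kinetic deprotonation at C6 gives the cross-conjugated lithium enolate, which is allylated on the face opposite the adjacent C7 substituent (enolate alkylation), so C6 is set with the allyl group trans to the side chain.

Step 5
Reactants: 8 6-allyl enone (6,7-trans)
Product: 11 8-hydroxy enone, via linear dienol silyl ether 9 (not isolated), via vinyl epoxide 10 (not isolated)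
Conditions: TBSOTf, Et3N, CH2Cl2, 0 °C → rt; then dimethyldioxirane, acetone, −78 → −40 °C; then AcOH, THF/H2O, 0 °C
Reagents that add atoms: dimethyldioxirane, CC1(C)OO1
Why: Soft enolisation under equilibrating conditions gives the linear 1-silyloxy-1,3-diene, in which A(1,2) strain between the C1 silyloxy group and the C6 allyl group holds the C6 and C7 substituents pseudo-axial, so the dioxirane epoxidises the electron-rich terminal C8=C9 bond anti to the C7 side chain and the epoxide opens to the trans 8-hydroxy enone (vinylogous Rubottom oxidation).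

Step 6
Reactants: 11 8-hydroxy enone
Product: 12 hydroxy epoxy ketone
Conditions: H2O2 (30% aq.), NaOH (cat.), MeOH, −10 °C
Reagents that add atoms: hydrogen peroxide, OO
Why: In this Weitz–Scheffer epoxidation the hydroperoxide adds axially to C9 of the half-chair with the C6, C7 and C8 substituents pseudo-equatorial, that is anti to the C7 side chain and syn to the hydrogen-bonding C8 hydroxyl, and the enolate closes on the same face, which sets C9 and places the C10 oxygen trans and the C10 methyl cis to the C7 side chain, as with carvone itself.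

Step 7
Reactants: 12 hydroxy epoxy ketone
Product: 13 8-O-TBS epoxy ketone
Conditions: TBSOTf, 2,6-lutidine, CH2Cl2, −78 °C
Reagents that add atoms: tert-butyldimethylsilyl trifluoromethanesulfonate, CC(C)(C)[Si](C)(C)OS(=O)(=O)C(F)(F)F
Why: Silylation of the secondary alcohol with a silyl triflate and a hindered pyridine base at low temperature should leave the epoxy ketone intact.

Step 8
Reactants: 13 8-O-TBS epoxy ketone
Product: 14 propenyl epoxy ketone
Conditions: RuHCl(CO)(PPh3)3 (cat.), toluene, 70 °C
Reagents that add atoms: none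
Why: Ruthenium hydride addition and β-hydride elimination (olefin isomerisation) move the monosubstituted double bond by one position to the thermodynamically preferred (E)-propenyl group, whereas the hindered 1,1-disubstituted C11=C13 alkene and the internal alkene just formed insert far more slowly, so C6 and C7 are not affected.

Step 9
Reactants: 14 propenyl epoxy ketone; 15 ethynylmagnesium bromide
Product: 16 epoxy ethynyl carbinol
Conditions: HC≡CMgBr, CeCl3, THF, −78 → −20 °C; then H2O
Reagents that add atoms: none
Why: The acetylide adds to the C1 carbonyl anti to the pseudo-axial epoxide C–O bond (Felkin–Anh polar control, the usual course for 2,3-epoxycyclohexanones, with the C6 propenyl group on the epoxide face as well), which sets C1 with the ethynyl group cis to the C10 methyl and trans to the propenyl group, while CeCl3 suppresses enolisation at the doubly activated C6–H.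

Step 10
Reactants: 16 epoxy ethynyl carbinol
Product: 17 ethynyl 1,10-diol
Conditions: LiEt3BH, THF, 0 °C → rt; then H2O
Reagents that add atoms: none
Why: Hydride opens the trisubstituted epoxide by SN2 attack at the secondary C9, anti to the oxygen and assisted by the neighbouring lithium alkoxide, because the fully substituted C10 is inaccessible, so the C10–O bond and its configuration are retained (reductive epoxide opening).

Step 11
Reactants: 17 ethynyl 1,10-diol
Product: 18 oxy-Cope precursor (10-O-TES)
Conditions: TESOTf (1.05 equiv), 2,6-lutidine, CH2Cl2, −78 °C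
Reagents that add atoms: triethylsilyl trifluoromethanesulfonate, CC[Si](CC)(CC)OS(=O)(=O)C(F)(F)F
Why: The equatorial C10 hydroxyl should be silylated in preference to the axial C1 hydroxyl, which is flanked by a quaternary and a tertiary carbon, and any C1 silyl ether would converge on the same alkoxide in step 12 by 1,4-O→O silyl transfer.

Step 12
Reactants: 18 oxy-Cope precursor (10-O-TES)
Product: 21 (2Z,5E)-cyclodecadienone, via potassium alkoxide 19 (not isolated), via potassium allenolate 20 (not isolated)
Conditions: KN(SiMe3)2 (1.1 equiv), 18-crown-6, THF, −78 → 25 °C; then AcOH, −78 °C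
Reagents that add atoms: none
Why: The crown-separated potassium alkoxide weakens the C1–C6 bond and triggers a concerted [3,3]-sigmatropic shift in which C1–C6 breaks and C3–C4 forms, giving a cyclic allenolate that is protonated at C2 on quenching to the (2Z)-enone. The closest known reaction type is the anionic oxy-Cope rearrangement of 1-alkynyl-2-alkenylcyclohexanols. The ten-membered ring arises by four-atom expansion of the six-membered ring through a six-centre chair-like transition state, not by an end-to-end cyclisation. C4 is set by chirality transfer from C6: with the methyl of the (E)-propenyl group pseudo-equatorial, C3 bonds to the alkene face that the departing C1–C6 bond occupied, which gives 4S. The step needs E geometry at C5=C6 and selective alkoxide formation; the first is secured by the trans-diequatorial ethynyl and propenyl groups on a chair that keeps the C7, C8 and O10 substituents equatorial, so that C7 is pseudo-equatorial in the transition state, and the second by one equivalent of a hindered amide base, which should leave the terminal alkyne unmetallated. Silyl shuttling between O1 and O10 would be harmless because only the more stable propargylic alkoxide can rearrange.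

Step 13
Reactants: 21 (2Z,5E)-cyclodecadienone
Product: 22 10-hydroxy dienone
Conditions: HF·pyridine, pyridine, THF, 0 °C
Reagents that add atoms: none
Why: The triethylsilyl ether next to the ketone is the most labile silyl group and should be cleaved selectively by buffered HF (selective desilylation), which spares the secondary TBS and primary TBDPS ethers and avoids base-induced conjugation of the skipped diene.

Step 14
Reactants: 22 10-hydroxy dienone
Product: 23 bis-silyl furanone
Conditions: PdCl2(MeCN)2 (cat.), CuCl, O2 (1 atm), Na2HPO4, DME, 50 °C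
Reagents that add atoms: none
Why: In this Wacker-type oxidative cyclisation the C10 hydroxyl adds to C3 of the enone activated by divalent palladium (5-endo oxypalladation) and β-hydride elimination from the palladium enolate restores C2=C3 inside the new 3(2H)-furanone ring, while CuCl/O2 returns zerovalent palladium to the divalent state; no stereocentre is formed and the buffer protects C4.

Step 15
Reactants: 23 bis-silyl furanone
Product: 24 furanone diol
Conditions: Bu4NF, AcOH, THF, 0 °C → rt
Reagents that add atoms: none
Why: Buffered fluoride cleaves the secondary TBS and the primary TBDPS ether in one operation (global desilylation), and acetic acid keeps the medium from enolising C4–H next to the vinylogous ester.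

Step 16
Reactants: 24 furanone diol
Product: 27 furanone lactone (5E), via enal 25 (not isolated), via lactol 26 (not isolated)
Conditions: TEMPO (cat.), PhI(OAc)2, CH2Cl2, rt
Reagents that add atoms: none
Why: The oxoammonium species oxidises the primary allylic alcohol selectively to the enal, the C8 hydroxyl closes the five-membered lactol and a second oxidation gives the α-methylene γ-lactone (oxidative lactonisation), trans-fused because C7 and C8 keep their configurations.

Step 17
Reactants: 27 furanone lactone (5E)
Product: 28 5,6-diol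
Conditions: OsO4 (cat.), N-methylmorpholine N-oxide, acetone/H2O, 0 °C
Reagents that add atoms: N-methylmorpholine N-oxide, C[N+]1([O-])CCOCC1; water, O
Why: Upjohn syn-dihydroxylation should occur at C5=C6, the only electron-rich alkene, on its peripheral face (the inner face is covered by the ring when the C4 methyl and the C7 lactone carbon are pseudo-equatorial), so both oxygens enter anti to the transannular C1–C3 segment, O5 syn to the C4 methyl, and the E alkene gives the 5S,6S diol.

Step 18
Reactants: 28 5,6-diol
Product: 29 CNP0141385.1 (target)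
Conditions: (iPrCO)2O, Et3N, DMAP (cat.), CH2Cl2, −40 °C
Reagents that add atoms: isobutyric anhydride, CC(C)C(=O)OC(=O)C(C)C
Why: Nucleophile-catalysed acyl transfer should favour the C6 hydroxyl beside the flat lactone ring over the C5 hydroxyl, which is crowded by the C4 methyl group and the furanone, and the low temperature limits acyl migration from O6 to O5.

Compound list
1 | (R)-carvone | CC1=CC[C@H](CC1=O)C(C)=C | starting material
2 | (R)-5-(3-chloroprop-1-en-2-yl)-2-methylcyclohex-2-en-1-one | O=C1C(C)=CC[C@@H](C(=C)CCl)C1 | intermediate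
3 | allylic acetate: 2-[(R)-4-methyl-5-oxocyclohex-3-en-1-yl]allyl acetate | O=C1C(C)=CC[C@@H](C(=C)COC(C)=O)C1 | intermediate
4 | (R)-5-(3-hydroxyprop-1-en-2-yl)-2-methylcyclohex-2-en-1-one | O=C1C(C)=CC[C@@H](C(=C)CO)C1 | intermediate
5 | 12-O-TBDPS enone: (R)-5-[3-(tert-butyldiphenylsilyloxy)prop-1-en-2-yl]-2-methylcyclohex-2-en-1-one | O=C1C(C)=CC[C@@H](C(=C)CO[Si](c2ccccc2)(c2ccccc2)C(C)(C)C)C1 | intermediate
6 | allyl bromide | C=CCBr | starting material
7 | lithium dienolate of 5 (enolate C1=C6, alkene C9=C10) | [Li+].[O-]C1=C[C@H](C(=C)CO[Si](c2ccccc2)(c2ccccc2)C(C)(C)C)CC=C1C | intermediate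
8 | 6-allyl enone: 5 carrying a 6-allyl group trans to the C7 side chain | O=C1C(C)=CC[C@@H](C(=C)CO[Si](c2ccccc2)(c2ccccc2)C(C)(C)C)[C@@H]1CC=C | intermediate
9 | linear dienol silyl ether: 1-(tert-butyldimethylsilyloxy)-1(10),8-diene derived from 8 | CC(C)(C)[Si](C)(C)OC1=C(C)C=C[C@@H](C(=C)CO[Si](c2ccccc2)(c2ccccc2)C(C)(C)C)[C@@H]1CC=C | intermediate
10 | vinyl epoxide: 8,9-epoxide of 9, oxygen anti to the C7 side chain | CC(C)(C)[Si](C)(C)OC1=C(C)[C@@H]2O[C@@H]2[C@@H](C(=C)CO[Si](c3ccccc3)(c3ccccc3)C(C)(C)C)[C@@H]1CC=C | intermediate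
11 | 8-hydroxy enone: 8 with an 8-hydroxyl trans to the C7 side chain | O=C1C(C)=C[C@H](O)[C@@H](C(=C)CO[Si](c2ccccc2)(c2ccccc2)C(C)(C)C)[C@@H]1CC=C | intermediate
12 | hydroxy epoxy ketone: 9,10-epoxide of 11, cis to the 8-hydroxyl and trans to the C7 side chain | O=C1[C@]2(C)O[C@@H]2[C@H](O)[C@@H](C(=C)CO[Si](c3ccccc3)(c3ccccc3)C(C)(C)C)[C@@H]1CC=C | intermediate
13 | 8-O-TBS epoxy ketone | O=C1[C@]2(C)O[C@@H]2[C@H](O[Si](C)(C)C(C)(C)C)[C@@H](C(=C)CO[Si](c3ccccc3)(c3ccccc3)C(C)(C)C)[C@@H]1CC=C | intermediate
14 | propenyl epoxy ketone: 13 with 6-[(E)-prop-1-enyl] in place of 6-allyl | O=C1[C@]2(C)O[C@@H]2[C@H](O[Si](C)(C)C(C)(C)C)[C@@H](C(=C)CO[Si](c3ccccc3)(c3ccccc3)C(C)(C)C)[C@@H]1/C=C/C | intermediate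
15 | ethynylmagnesium bromide | C#C[Mg]Br | starting material
16 | epoxy ethynyl carbinol: 1-ethynyl-9,10-epoxycyclohexan-1-ol, 1-OH cis to the epoxide, ethynyl trans to the 6-propenyl group | C#C[C@@]1(O)[C@]2(C)O[C@@H]2[C@H](O[Si](C)(C)C(C)(C)C)[C@@H](C(=C)CO[Si](c3ccccc3)(c3ccccc3)C(C)(C)C)[C@@H]1/C=C/C | intermediate
17 | ethynyl 1,10-diol: 10-OH cis to 1-OH and to 8-OTBS, C9 now CH2 | C#C[C@@]1(O)[C@](C)(O)C[C@H](O[Si](C)(C)C(C)(C)C)[C@@H](C(=C)CO[Si](c2ccccc2)(c2ccccc2)C(C)(C)C)[C@@H]1/C=C/C | intermediate
18 | oxy-Cope precursor: 10-O-triethylsilyl ether of 17, a 1-ethynyl-2-[(E)-propenyl]cyclohexanol | C#C[C@@]1(O)[C@](C)(O[Si](CC)(CC)CC)C[C@H](O[Si](C)(C)C(C)(C)C)[C@@H](C(=C)CO[Si](c2ccccc2)(c2ccccc2)C(C)(C)C)[C@@H]1/C=C/C | intermediate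
19 | potassium alkoxide of 18 at O1 | C#C[C@@]1([O-])[C@](C)(O[Si](CC)(CC)CC)C[C@H](O[Si](C)(C)C(C)(C)C)[C@@H](C(=C)CO[Si](c2ccccc2)(c2ccccc2)C(C)(C)C)[C@@H]1/C=C/C.[K+] | intermediate
20 | potassium allenolate: ten-membered cyclodeca-1,2,5-trien-1-olate, (5E), allene axis as set by the rearrangement | [K+].[O-]C1=C=C[C@@H](C)/C=C/[C@H](C(=C)CO[Si](c2ccccc2)(c2ccccc2)C(C)(C)C)[C@@H](O[Si](C)(C)C(C)(C)C)C[C@@]1(C)O[Si](CC)(CC)CC | intermediate
21 | (2Z,5E)-cyclodecadienone: 4-methyl, 7-[1-(TBDPS-oxymethyl)vinyl], 8-OTBS, 10-methyl, 10-OTES | O=C1/C=C\[C@@H](C)/C=C/[C@H](C(=C)CO[Si](c2ccccc2)(c2ccccc2)C(C)(C)C)[C@@H](O[Si](C)(C)C(C)(C)C)C[C@@]1(C)O[Si](CC)(CC)CC | intermediate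
22 | 10-hydroxy dienone | O=C1/C=C\[C@@H](C)/C=C/[C@H](C(=C)CO[Si](c2ccccc2)(c2ccccc2)C(C)(C)C)[C@@H](O[Si](C)(C)C(C)(C)C)C[C@@]1(C)O | intermediate
23 | bis-silyl furanone: 3,10-oxygen-bridged 3(2H)-furanone, (5E), 8-OTBS, 12-OTBDPS | O=C1C=C2[C@@H](C)/C=C/[C@H](C(=C)CO[Si](c3ccccc3)(c3ccccc3)C(C)(C)C)[C@@H](O[Si](C)(C)C(C)(C)C)C[C@@]1(C)O2 | intermediate
24 | furanone diol (8-OH, 12-OH) | O=C1C=C2[C@@H](C)/C=C/[C@H](C(=C)CO)[C@@H](O)C[C@@]1(C)O2 | intermediate
25 | enal: 12-aldehyde of 24 | O=C1C=C2[C@@H](C)/C=C/[C@H](C(=C)C=O)[C@@H](O)C[C@@]1(C)O2 | intermediate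
26 | lactol: 8,12-hemiacetal, anomeric mixture | O=C1C=C2[C@@H](C)/C=C/[C@@H]3C(=C)C(O)O[C@H]3C[C@@]1(C)O2 | intermediate
27 | furanone lactone (5E): trans-fused α-methylene 8,12-lactone | O=C1C=C2[C@@H](C)/C=C/[C@@H]3C(=C)C(=O)O[C@H]3C[C@@]1(C)O2 | intermediate
28 | 5,6-diol (4S,5S,6S,7S,8S,10R) | C=C1C(=O)O[C@H]2C[C@@]3(C)OC(=CC3=O)[C@@H](C)[C@H](O)[C@@H](O)[C@H]12 | intermediate
29 | CNP0141385.1, the 6-O-isobutyrate (4S,5S,6S,7R,8S,10R) | C=C1C(=O)O[C@H]2C[C@@]3(C)OC(=CC3=O)[C@@H](C)[C@H](O)[C@@H](OC(=O)C(C)C)[C@H]12 | target

Total step count: 18. Longest linear sequence: 18 steps from (R)-carvone; the route is fully linear, with 6 and 15 entering as small building blocks.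

Steps most likely to fail

Step 12. The crowded tertiary alkoxide may be diverted before it reaches the chair-like transition state, by metallation of the terminal alkyne, by loss of acetylide in a retro-addition, or by unproductive silyl transfer. The fallback sets out from 18: TMSOTf and 2,6-lutidine give the C1 trimethylsilyl ether F1, which is heated in o-dichlorobenzene at about 190 °C. The neutral siloxy-Cope shift should pass through the same chair and give the cyclic silyl allenyl ether F2. Oxalic acid in wet THF then protonates C2 and hydrolyses the enol ether, and the route is rejoined at 21.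

Step 14. The 5-endo oxypalladation may be slow in the macrocycle, so that allylic C–H activation at C4 or alkene migration by a palladium hydride takes over. The fallback sets out from 22: catalytic camphorsulfonic acid in CH2Cl2 adds the C10 hydroxyl to C3 (acid-catalysed oxa-Michael addition) and gives the saturated 3-oxotetrahydrofuran F3. LiN(SiMe3)2 and PhSeBr at −78 °C, kept cold to prevent retro-Michael opening, give the 2-phenylselanyl ketone F4. H2O2 at 0 °C then brings about selenoxide syn-elimination toward C3–H, and the route is rejoined at 23.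

Step 18. Acyl transfer may not discriminate between the two secondary hydroxyls, or may prefer O5, and the ester may migrate between O6 and O5. The fallback uses the same steric preference the other way round and sets out from 28: TESCl and imidazole at −20 °C silylate the more reactive hydroxyl and, if that is O5, give the 5-O-triethylsilyl ether F5. Isobutyryl chloride with pyridine and DMAP then acylates O6 to the silyl isobutyrate F6, and HF·pyridine removes the silyl group, so that the route is rejoined at 29.

Further compounds
F1 | step 12 | C1 trimethylsilyl ether of 18 | C#C[C@@]1(O[Si](C)(C)C)[C@](C)(O[Si](CC)(CC)CC)C[C@H](O[Si](C)(C)C(C)(C)C)[C@@H](C(=C)CO[Si](c2ccccc2)(c2ccccc2)C(C)(C)C)[C@@H]1/C=C/C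
F2 | step 12 | cyclic silyl allenyl ether (1-trimethylsilyloxycyclodeca-1,2,5-triene, allene axis undefined) | C[Si](C)(C)OC1=C=C[C@@H](C)/C=C/[C@H](C(=C)CO[Si](c2ccccc2)(c2ccccc2)C(C)(C)C)[C@@H](O[Si](C)(C)C(C)(C)C)C[C@@]1(C)O[Si](CC)(CC)CC
F3 | step 14 | saturated 3-oxotetrahydrofuran (2,3-dihydro analogue of 23, C3 undefined) | O=C1CC2[C@@H](C)/C=C/[C@H](C(=C)CO[Si](c3ccccc3)(c3ccccc3)C(C)(C)C)[C@@H](O[Si](C)(C)C(C)(C)C)C[C@@]1(C)O2
F4 | step 14 | 2-phenylselanyl ketone (C2 and C3 undefined) | O=C1C([Se]c3ccccc3)C2[C@@H](C)/C=C/[C@H](C(=C)CO[Si](c4ccccc4)(c4ccccc4)C(C)(C)C)[C@@H](O[Si](C)(C)C(C)(C)C)C[C@@]1(C)O2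
F5 | step 18 | 5-O-triethylsilyl ether of 28 | C=C1C(=O)O[C@H]2C[C@@]3(C)OC(=CC3=O)[C@@H](C)[C@H](O[Si](CC)(CC)CC)[C@@H](O)[C@H]12
F6 | step 18 | 5-O-triethylsilyl 6-O-isobutyrate | C=C1C(=O)O[C@H]2C[C@@]3(C)OC(=CC3=O)[C@@H](C)[C@H](O[Si](CC)(CC)CC)[C@@H](OC(=O)C(C)C)[C@H]12
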